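**Strategy.** The plan cuts the C2–C3 bond, the one bond common to the pyranone (ring C) and the oxepine. C3 is the only enolisable carbon of a ring A aryl ketone, and its chain (C9, stereocentre C10) ends at the ether oxygen of a ring B salicylate whose ester carbon is C2. One intramolecular Claisen condensation therefore closes the seven-membered ring and creates the 1,3-diketone that cyclodehydrates onto the ring A phenol to give the flavone. The precursor is a MOM-protected ring A ketone carrying an (R)-4-aryloxy-5-methyl-5-(triethylsilyloxy)hexanoyl chain, built from L-glutamic acid 5-benzyl ester (C10), a salicylate (ring B) and a lithiated ring A arene.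

Key step: step 13

Remark on the chemistry: flavone numbering is used (O1, C2, C3, C4, ring A C5–C8, ring B primed); C9 is the oxepine CH2, C10 the stereocentre, C11 the carbinol carbon. Grignard and alkyllithium reagents are taken as commercial solutions.

**Step 1**
Reactants: 1 methyl 2,4-dihydroxybenzoate
Product: 2 methyl 2-hydroxy-4-(methoxymethoxy)benzoate
Conditions: MOMCl (1.1 equiv), i-Pr2NEt, CH2Cl2, 0 °C → rt
Reagents that add atoms: chloromethyl methyl ether, COCCl
Why: Phenol O-alkylation (acetal protection) should go to the 4-OH because the 2-OH is tied up in a hydrogen bond to the ester carbonyl and is far less nucleophilic.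

**Step 2**
Reactants: 3 L-glutamic acid 5-benzyl ester
Product: 4 (S)-5-(benzyloxy)-2-hydroxy-5-oxopentanoic acid
Conditions: NaNO2, 1 M aq. H2SO4, 0 °C → rt
Reagents that add atoms: water, O
Why: Diazotisation–hydrolysis of an α-amino acid replaces NH2 by OH with net retention through neighbouring-group participation of the α-carboxylate (double inversion), so the future C10 starts as the S carbinol.

**Step 3**
Reactants: 4 (S)-5-(benzyloxy)-2-hydroxy-5-oxopentanoic acid
Product: 5 5-benzyl 1-methyl (S)-2-hydroxypentanedioate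
Conditions: MeI, KHCO3, DMF, rt
Reagents that add atoms: iodomethane, CI
Why: Carboxylate O-alkylation (SN2 on MeI) esterifies the acid under conditions too weakly basic to touch the secondary hydroxyl, the benzyl ester or the stereocentre.

**Step 4**
Reactants: 2 methyl 2-hydroxy-4-(methoxymethoxy)benzoate; 5 5-benzyl 1-methyl (S)-2-hydroxypentanedioate
Product: 6 5-benzyl 1-methyl (R)-2-[5-(methoxymethoxy)-2-(methoxycarbonyl)phenoxy]pentanedioate
Conditions: PPh3, DIAD, THF, 0 °C → rt
Reagents that add atoms: none
Why: Mitsunobu etherification of an α-hydroxy ester by a phenol is a clean SN2 displacement, so the S carbinol of 5 is inverted to the R aryl ether that becomes C10.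

**Step 5**
Reactants: 6 5-benzyl 1-methyl (R)-2-[5-(methoxymethoxy)-2-(methoxycarbonyl)phenoxy]pentanedioate
Product: 7 (R)-5-methoxy-4-[5-(methoxymethoxy)-2-(methoxycarbonyl)phenoxy]-5-oxopentanoic acid
Conditions: H2 (1 atm), 10% Pd/C, EtOAc, rt
Reagents that add atoms: none
Why: Hydrogenolysis of the benzyl ester frees the distal acid without affecting the methyl esters, the MOM acetal or the aryl alkyl ether, and so tells the two ends of the glutarate apart.

**Step 6**
Reactants: 7 (R)-5-methoxy-4-[5-(methoxymethoxy)-2-(methoxycarbonyl)phenoxy]-5-oxopentanoic acid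
Product: 9 (R)-5-hydroxy-4-[5-(methoxymethoxy)-2-(methoxycarbonyl)phenoxy]-5-methylhexanoic acid, via keto acid 8 (not isolated)
Conditions: MeMgBr (3.3 equiv), THF, −78 → −20 °C; aq. citric acid
Reagents that add atoms: methylmagnesium bromide, C[Mg]Br
Why: Grignard double addition: the first equivalent makes the inert carboxylate, the inductively activated α-aryloxy methyl ester then takes two methyl groups through ketone 8, and the ring B benzoate should be spared at low temperature because its ortho and para oxygen donors and its ortho substituent make it a poor electrophile; C10 is not a reacting centre and keeps its configuration.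

**Step 7**
Reactants: 9 (R)-5-hydroxy-4-[5-(methoxymethoxy)-2-(methoxycarbonyl)phenoxy]-5-methylhexanoic acid
Product: 10 methyl 2-{[(3R)-2,2-dimethyl-6-oxooxan-3-yl]oxy}-4-(methoxymethoxy)benzoate
Conditions: EDC·HCl, DMAP (cat.), CH2Cl2, 0 °C → rt
Reagents that add atoms: none
Why: Carbodiimide (Steglich-type) activation of the acid lets the tertiary hydroxyl close the six-membered lactone, which turns the chain terminus (future C4) into an acylating agent.

**Step 8**
Reactants: 11 4-hydroxy-2,6-dimethoxybenzaldehyde
Product: 12 2,6-dimethoxy-4-(methoxymethoxy)benzaldehyde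
Conditions: MOMCl, i-Pr2NEt, CH2Cl2, 0 °C → rt
Reagents that add atoms: chloromethyl methyl ether, COCCl
Why: Acetal protection of the only phenol installs the group that later directs ortho-lithiation and finally releases the oxygen that becomes O1.

**Step 9**
Reactants: 12 2,6-dimethoxy-4-(methoxymethoxy)benzaldehyde
Product: 13 (±)-1-[2,6-dimethoxy-4-(methoxymethoxy)phenyl]-3-methylbutan-1-ol
Conditions: i-BuMgBr, THF, −20 → 0 °C
Reagents that add atoms: isobutylmagnesium bromide, CC(C)C[Mg]Br
Why: Grignard 1,2-addition to the aldehyde brings in the four side-chain carbons; the new carbinol centre forms as a racemate and is removed in the next step.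

**Step 10**
Reactants: 13 (±)-1-[2,6-dimethoxy-4-(methoxymethoxy)phenyl]-3-methylbutan-1-ol
Product: 15 1,3-dimethoxy-5-(methoxymethoxy)-2-[(E)-3-methylbut-1-en-1-yl]benzene, via benzylic mesylate 14 (not isolated)
Conditions: MsCl, Et3N, DMAP (cat.), CH2Cl2, 0 → 40 °C
Reagents that add atoms: none
Why: Sulfonylation–elimination (E1 type): the mesylate of this 2,4,6-trioxygenated benzylic alcohol should ionise readily and lose a proton from the only β-carbon, giving the styrene-type alkene as the thermodynamically preferred E isomer under base, with no acid that could harm the acetal.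

**Step 11**
Reactants: 15 1,3-dimethoxy-5-(methoxymethoxy)-2-[(E)-3-methylbut-1-en-1-yl]benzene; 10 methyl 2-{[(3R)-2,2-dimethyl-6-oxooxan-3-yl]oxy}-4-(methoxymethoxy)benzoate
Product: 17 methyl 2-{[(3R)-6-{2,4-dimethoxy-6-(methoxymethoxy)-3-[(E)-3-methylbut-1-en-1-yl]phenyl}-2-hydroxy-2-methyl-6-oxohexan-3-yl]oxy}-4-(methoxymethoxy)benzoate, via aryllithium 16 (not isolated)
Conditions: n-BuLi, TMEDA, THF, −20 → 0 °C; then 10, −78 °C; aq. NH4Cl at −78 °C
Reagents that add atoms: none
Why: Directed ortho-metalation takes place at the position flanked by OMOM and OMe (the two such positions are equivalent), and the aryllithium opens the δ-lactone by acyl substitution to a lithium lactolate that resists a second addition, the lactone being far more electrophilic at −78 °C than the deactivated, hindered ring B benzoate.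

**Step 12**
Reactants: 17 (hydroxy ketone, name as in step 11)
Product: 18 methyl 2-{[(3R)-6-{2,4-dimethoxy-6-(methoxymethoxy)-3-[(E)-3-methylbut-1-en-1-yl]phenyl}-2-methyl-6-oxo-2-[(triethylsilyl)oxy]hexan-3-yl]oxy}-4-(methoxymethoxy)benzoate
Conditions: Et3SiOTf, 2,6-lutidine, CH2Cl2, −78 → −20 °C
Reagents that add atoms: triethylsilyl trifluoromethanesulfonate, CC[Si](CC)(CC)OS(=O)(=O)C(F)(F)F
Why: Silyl triflate silylation is the standard way to cap a tertiary alcohol, and the cold, lutidine-buffered medium should leave the acetals, the ketone and the electron-rich alkene alone.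

**Step 13**
Reactants: 18 (silyl-protected keto ester, name as in step 12)
Product: 20 {2,4-dimethoxy-6-(methoxymethoxy)-3-[(E)-3-methylbut-1-en-1-yl]phenyl}{(2R)-5-hydroxy-8-(methoxymethoxy)-2-{2-[(triethylsilyl)oxy]propan-2-yl}-2,3-dihydro-1-benzoxepin-4-yl}methanone (enol form of the cyclic 1,3-diketone), via lithium enolate 19 (not isolated)
Conditions: LiN(SiMe3)2 (3 equiv), THF, −78 °C → rt; aq. NH4Cl
Reagents that add atoms: none
Why: LiN(SiMe3)2 removes a proton from C3, the only enolisable carbon, to give lithium enolate 19, whose carbon adds to the ring B ester carbonyl (the future C2); loss of methoxide gives the cyclic 1,3-diketone, which a second equivalent of base converts into its stabilised enolate and so pulls the equilibrium forward. The closest known reaction is the Dieckmann-type intramolecular Claisen condensation used to make 1-benzoxepin-5-ones from 4-(2-alkoxycarbonylphenoxy)butanoates, here with a ketone enolate as in the C-acylation of a Baker–Venkataraman sequence. The oxepine closes in a 7-exo-trig mode (enolate double bond exocyclic to the new ring), helped by the ortho-disubstituted arene that holds ester and chain close together. No stereocentre is formed; C10 bears no acidic hydrogen and its aryloxy group is γ to the ketone, so neither epimerisation nor β-elimination is open. The step needs C-acylation at C3 by the benzoate only: the single α-carbon fixes the site of enolisation, the silyl ether stops the C11 oxygen from lactonising onto the ester, and the MOM ether keeps the ring A oxygen from acting as a phenoxide nucleophile.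

**Step 14**
Reactants: 20 (enol diketone, name as in step 13)
Product: 22 5-O-methyl ether of the target, i.e. (10R)-4'-hydroxy-5,7-dimethoxy-6-[(E)-3-methylbut-1-en-1-yl]flavone whose C3 and 2'-oxygen are bridged by CH2 (C9)–CH (C10) carrying C(CH3)2OH, via phenolic diketone 21 (not isolated)
Conditions: 3 M aq. HCl–MeOH (1:10), THF, 45 °C
Reagents that add atoms: none
Why: Acid-catalysed acetal and silyl ether cleavage followed by the cyclodehydration that ends a Baker–Venkataraman flavone synthesis: once the MOM group ortho to the ketone is gone, the ring A phenol of 21 should add to the ring-B-side carbonyl (C2) and lose water to give the aromatic pyranone, the 5-O-methyl group ensuring that only this oxygen can close the ring, and C10 is not touched.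

**Step 15**
Reactants: 22 (5-O-methyl flavone, as in step 14)
Product: 23 target, (10R)-5,4'-dihydroxy-7-methoxy-6-[(E)-3-methylbut-1-en-1-yl]flavone whose C3 and 2'-oxygen are bridged by CH2 (C9)–CH (C10) carrying C(CH3)2OH (CNP0216454.1)
Conditions: MgI2·OEt2 (4 equiv), THF–toluene, 70 °C; 1 M aq. HCl
Reagents that add atoms: none
Why: Chelation-assisted Lewis-acid O-demethylation: magnesium bridges the C4 carbonyl and the peri 5-methoxy oxygen so that iodide should remove only that methyl group, while the 7-methoxy group, the tertiary alcohol, the alkene and C10 are not activated.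

**Compound list**

1 | methyl 2,4-dihydroxybenzoate | COC(=O)c1ccc(O)cc1O | starting material
2 | methyl 2-hydroxy-4-(methoxymethoxy)benzoate | COCOc1ccc(C(=O)OC)c(O)c1 | intermediate
3 | L-glutamic acid 5-benzyl ester, (S)-2-amino-5-(benzyloxy)-5-oxopentanoic acid | N[C@@H](CCC(=O)OCc1ccccc1)C(=O)O | starting material
4 | (S)-5-(benzyloxy)-2-hydroxy-5-oxopentanoic acid | O[C@@H](CCC(=O)OCc1ccccc1)C(=O)O | intermediate
5 | 5-benzyl 1-methyl (S)-2-hydroxypentanedioate | COC(=O)[C@@H](O)CCC(=O)OCc1ccccc1 | intermediate
6 | 5-benzyl 1-methyl (R)-2-[5-(methoxymethoxy)-2-(methoxycarbonyl)phenoxy]pentanedioate | O=C(CC[C@H](C(=O)OC)Oc1cc(OCOC)ccc1C(=O)OC)OCc1ccccc1 | intermediate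
7 | (R)-5-methoxy-4-[5-(methoxymethoxy)-2-(methoxycarbonyl)phenoxy]-5-oxopentanoic acid | OC(=O)CC[C@H](C(=O)OC)Oc1cc(OCOC)ccc1C(=O)OC | intermediate
8 | (R)-4-[5-(methoxymethoxy)-2-(methoxycarbonyl)phenoxy]-5-oxohexanoic acid (present as its magnesium carboxylate) | OC(=O)CC[C@H](C(C)=O)Oc1cc(OCOC)ccc1C(=O)OC | intermediate (not isolated)
9 | (R)-5-hydroxy-4-[5-(methoxymethoxy)-2-(methoxycarbonyl)phenoxy]-5-methylhexanoic acid | OC(=O)CC[C@H](C(C)(C)O)Oc1cc(OCOC)ccc1C(=O)OC | intermediate
10 | methyl 2-{[(3R)-2,2-dimethyl-6-oxooxan-3-yl]oxy}-4-(methoxymethoxy)benzoate | O=C1CC[C@H](C(C)(C)O1)Oc1cc(OCOC)ccc1C(=O)OC | intermediate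
11 | 4-hydroxy-2,6-dimethoxybenzaldehyde | COc1cc(O)cc(OC)c1C=O | starting material
12 | 2,6-dimethoxy-4-(methoxymethoxy)benzaldehyde | COCOc1cc(OC)c(C=O)c(OC)c1 | intermediate
13 | (±)-1-[2,6-dimethoxy-4-(methoxymethoxy)phenyl]-3-methylbutan-1-ol | COCOc1cc(OC)c(C(O)CC(C)C)c(OC)c1 | intermediate
14 | (±)-1-[2,6-dimethoxy-4-(methoxymethoxy)phenyl]-3-methylbutyl methanesulfonate | COCOc1cc(OC)c(C(OS(C)(=O)=O)CC(C)C)c(OC)c1 | intermediate (not isolated)
15 | 1,3-dimethoxy-5-(methoxymethoxy)-2-[(E)-3-methylbut-1-en-1-yl]benzene | COCOc1cc(OC)c(/C=C/C(C)C)c(OC)c1 | intermediate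
16 | {2,4-dimethoxy-6-(methoxymethoxy)-3-[(E)-3-methylbut-1-en-1-yl]phenyl}lithium | COCOc1cc(OC)c(/C=C/C(C)C)c(OC)c1[Li] | intermediate (not isolated)
17 | methyl 2-{[(3R)-6-{2,4-dimethoxy-6-(methoxymethoxy)-3-[(E)-3-methylbut-1-en-1-yl]phenyl}-2-hydroxy-2-methyl-6-oxohexan-3-yl]oxy}-4-(methoxymethoxy)benzoate | COCOc1cc(OC)c(/C=C/C(C)C)c(OC)c1C(=O)CC[C@H](C(C)(C)O)Oc1cc(OCOC)ccc1C(=O)OC | intermediate
18 | methyl 2-{[(3R)-6-{2,4-dimethoxy-6-(methoxymethoxy)-3-[(E)-3-methylbut-1-en-1-yl]phenyl}-2-methyl-6-oxo-2-[(triethylsilyl)oxy]hexan-3-yl]oxy}-4-(methoxymethoxy)benzoate (key-step precursor) | COCOc1cc(OC)c(/C=C/C(C)C)c(OC)c1C(=O)CC[C@H](C(C)(C)O[Si](CC)(CC)CC)Oc1cc(OCOC)ccc1C(=O)OC | intermediate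
19 | lithium enolate of 18 at C3 (drawn as the Z enolate; its geometry is of no consequence) | COCOc1cc(OC)c(/C=C/C(C)C)c(OC)c1/C(O[Li])=C/C[C@H](C(C)(C)O[Si](CC)(CC)CC)Oc1cc(OCOC)ccc1C(=O)OC | intermediate (not isolated)
20 | {2,4-dimethoxy-6-(methoxymethoxy)-3-[(E)-3-methylbut-1-en-1-yl]phenyl}{(2R)-5-hydroxy-8-(methoxymethoxy)-2-{2-[(triethylsilyl)oxy]propan-2-yl}-2,3-dihydro-1-benzoxepin-4-yl}methanone (key-step product, enol form) | COCOc1cc(OC)c(/C=C/C(C)C)c(OC)c1C(=O)C1=C(O)c2ccc(OCOC)cc2O[C@@H](C(C)(C)O[Si](CC)(CC)CC)C1 | intermediate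
21 | {6-hydroxy-2,4-dimethoxy-3-[(E)-3-methylbut-1-en-1-yl]phenyl}[(2R)-5,8-dihydroxy-2-(2-hydroxypropan-2-yl)-2,3-dihydro-1-benzoxepin-4-yl]methanone | Oc1cc(OC)c(/C=C/C(C)C)c(OC)c1C(=O)C1=C(O)c2ccc(O)cc2O[C@@H](C(C)(C)O)C1 | intermediate (not isolated)
22 | 5-O-methyl ether of the target: (10R)-4'-hydroxy-5,7-dimethoxy-6-[(E)-3-methylbut-1-en-1-yl]flavone with C3 and O-2' bridged by CH2–CH[C(CH3)2OH] | COc1cc2oc3c(c(=O)c2c(OC)c1/C=C/C(C)C)C[C@H](C(C)(C)O)Oc1cc(O)ccc1-3 | intermediate
23 | CNP0216454.1: (10R)-5,4'-dihydroxy-7-methoxy-6-[(E)-3-methylbut-1-en-1-yl]flavone with C3 and O-2' bridged by CH2–CH[C(CH3)2OH] | COc1cc2oc3c(c(=O)c2c(O)c1/C=C/C(C)C)C[C@H](C(C)(C)O)Oc1cc(O)ccc1-3 | target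

**Step count.** Total: 15 steps. Longest linear sequence: 11 steps (3 → 23 through steps 2–7 and 11–15).

**Steps most likely to fail**

Step 13. The hindered lithium enolate may add too slowly to the electron-rich, ortho-substituted benzoate, so that proton return on work-up, slow loss of the silyl group or intermolecular condensation take over. The fallback replaces the methyl ester by a much stronger acyl donor. It sets out from 18: LiOH in THF–MeOH–H2O at 50 °C should hydrolyse the ring B ester to the carboxylic acid F1. 1,1'-Carbonyldiimidazole in THF at rt would turn it into the acyl imidazolide F2. LiN(SiMe3)2 in THF (−78 → 0 °C) would then effect the same C3–C2 bond formation by enolate C-acylation with the azolide, and the route is rejoined at 20.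

Step 14. Protic acid may add solvent to the electron-rich alkene or oligomerise it before ring A is deactivated by pyranone formation, and the freed tertiary alcohol may trap the diketone as a cyclic ketal. The fallback unmasks in stages and without protic acid, setting out from 20. Me3SiOTf with 2,2'-bipyridyl in CH2Cl2 at 0 °C, then water, should cleave both aryl MOM ethers and keep the silyl ether, giving the bis-phenol diketone F3. Catalytic pyridinium p-toluenesulfonate in toluene over 4 Å sieves at 60 °C would cyclodehydrate it to the silyl-protected flavone F4, in a medium free of nucleophilic solvent and with the C11 oxygen still blocked. Bu4NF buffered with AcOH in THF would remove the silyl group, and the route is rejoined at 22.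

Step 11. The basic, hindered aryllithium may deprotonate the lactone next to its carbonyl instead of adding, or the lithium lactolate may open and let the tertiary alkoxide attack the ring B ester. The fallback uses an open-chain, chelating acyl donor with the tertiary oxygen already capped, setting out from 10. MeNH(OMe)·HCl with i-PrMgCl in THF at −20 °C should open the lactone to the hydroxy Weinreb amide F5. Et3SiOTf and 2,6-lutidine would give the silylated Weinreb amide F6. Aryllithium 16 (from 15 as in step 11) added at −78 °C would form a chelated adduct that collapses only on work-up, giving the ketone directly, so the route is rejoined at 18 and step 12 is no longer needed.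

**Further compounds**

F1 | step 13 | 2-{[(3R)-6-{2,4-dimethoxy-6-(methoxymethoxy)-3-[(E)-3-methylbut-1-en-1-yl]phenyl}-2-methyl-6-oxo-2-[(triethylsilyl)oxy]hexan-3-yl]oxy}-4-(methoxymethoxy)benzoic acid | COCOc1cc(OC)c(/C=C/C(C)C)c(OC)c1C(=O)CC[C@H](C(C)(C)O[Si](CC)(CC)CC)Oc1cc(OCOC)ccc1C(=O)O
F2 | step 13 | acyl imidazolide of F1 (ring B C(=O)–N-imidazolyl) | COCOc1cc(OC)c(/C=C/C(C)C)c(OC)c1C(=O)CC[C@H](C(C)(C)O[Si](CC)(CC)CC)Oc1cc(OCOC)ccc1C(=O)n1ccnc1
F3 | step 14 | {6-hydroxy-2,4-dimethoxy-3-[(E)-3-methylbut-1-en-1-yl]phenyl}{(2R)-5,8-dihydroxy-2-{2-[(triethylsilyl)oxy]propan-2-yl}-2,3-dihydro-1-benzoxepin-4-yl}methanone | Oc1cc(OC)c(/C=C/C(C)C)c(OC)c1C(=O)C1=C(O)c2ccc(O)cc2O[C@@H](C(C)(C)O[Si](CC)(CC)CC)C1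
F4 | step 14 | C11 O-triethylsilyl ether of 22 | COc1cc2oc3c(c(=O)c2c(OC)c1/C=C/C(C)C)C[C@H](C(C)(C)O[Si](CC)(CC)CC)Oc1cc(O)ccc1-3
F5 | step 11 | methyl 2-{[(3R)-2-hydroxy-6-[methoxy(methyl)amino]-2-methyl-6-oxohexan-3-yl]oxy}-4-(methoxymethoxy)benzoate | CON(C)C(=O)CC[C@H](C(C)(C)O)Oc1cc(OCOC)ccc1C(=O)OC
F6 | step 11 | methyl 2-{[(3R)-6-[methoxy(methyl)amino]-2-methyl-6-oxo-2-[(triethylsilyl)oxy]hexan-3-yl]oxy}-4-(methoxymethoxy)benzoate | CON(C)C(=O)CC[C@H](C(C)(C)O[Si](CC)(CC)CC)Oc1cc(OCOC)ccc1C(=O)OC
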